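## The problem

7'-O-Methylagathisflavone (22) consists of two apigenin-type flavones. Unit one (rings A, B, C, plain locants) carries the 7-methoxy group and is bonded through C8 to C6'' of unit two (rings A'', B'', C'', double-primed locants; the B-ring oxygens are O4' and O4'''). The C8–C6'' bond has four ortho oxygen substituents: O1 on C8a, the methoxy group on C7, and the hydroxyls on C5'' and C7''. It is therefore the most crowded bond in the molecule and a poor candidate for late cross-coupling.

There is no stereocentre. The hindered axis is the only stereogenic element, so nothing has to be relayed or controlled.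

The real difficulty is constitutional. Six oxygens on two phloroglucinol rings must end up as one methyl ether, three free hydroxyls and two pyranone oxygens. The 8-linkage of unit one and the 6-linkage of unit two must also be fixed so that they cannot interchange.

Interchange is a real danger. 5-Hydroxyflavones open and reclose in hot mineral acid (Wessely–Moser rearrangement), and any intermediate with two free hydroxyls beside one acyl group can close either way. In addition, pyranones are opened by hot alkoxide, and the electron-rich rings are attacked by oxidants and by benzyl or formaldehyde-derived cations.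

The enabling feature is ring A. It bears oxygen on C8a, C5 and C7 in a 1,3,5-pattern, hydrogen on C4a and C6, and the aryl group on C8. A ketene carbonyl carbon (C8a), an ynol ether carbon (C5) and an enol ether carbon (C7) can be joined to give exactly this ring. Each oxygen then arrives in a different state: free OH, OEt and OMe.

## Retrosynthesis

**22 to 21.** Only O–alkyl bonds are cut: four O–benzyl bonds (O4', O4''', O5'', O7'') and the O5–ethyl bond.
- The group on O5 is set by the alkyne of the key step. Ethyl belongs to the one ynol ether that is sold and that tolerates 80 °C. tert-Butyl and benzyl ynol ethers fragment or rearrange below that temperature.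
- The C4 carbonyl in the peri position makes the O5 ether chelation-activated. The O7 methyl ether has no such help.
- The forward reaction must cleave five ethers and spare the sixth without hot protic acid.

**21 to 16 and 17.** Both pyranones are opened at O1–C2 (21 to bis-ynone 19, closing forward through bis-enaminone 20). They are then cut at C3–C4 (19 to bis-carbinol 18, then to dialdehyde 16 and two molecules of alkyne 17).
- The neighbouring C2–C3 cut (diketone logic) needs a bis-acetophenone. Making one on this biphenyl requires a Lewis acid next to the O5'' benzyl ether, the group that guards the 6-linkage.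
- The C3–C4 cut needs only aldehydes and basic or neutral reagents.
- Every operation is twofold. Compound 16 is just the biphenyl core, four rings smaller than 21.
- The forward closure must be 6-endo.

**16 to 14.** The bonds C4a–C4 and C4a''–C4'' are cut (16 to diol 15), and the acetal on O4' is restored (15 to 14).
- Formaldehyde delivered by a magnesium phenoxide can reach ortho carbons only.
- In ring A the sole free ortho carbon is C4a, so the equally activated para carbon C6 stays untouched.
- In ring A'' the two ortho carbons are equivalent.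
- An intermolecular acylation would have to distinguish C4a from C6 by electronics alone.

**14 to 8 and 9.** Ring A is taken apart completely. The bonds cut are C6–C7, C5–C6, C4a–C8a and C8–C8a. This leads back through cyclohexadienone 13, dienylketene 12, vinylcyclobutenone 11 and vinylketene 10 to diazoketone 8 and ethoxyacetylene 9.
- The neighbouring cut, C8–C6'', would need a coupling with four ortho substituents. Here that bond already exists in 8 as an ordinary aryl–CH bond.
- Ring A is chosen rather than ring A'' because ring A'' is symmetric when protected and can be bought as 1. Ring A has three different oxygens.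
- A pentasubstituted benzene becomes an open chain plus a two-carbon alkyne.
- The forward cascade needs one alkyne orientation and a feasible closure at the aryl-bearing terminus.

**8 to 3 and 4.** The bond between the diazo carbon (future C6) and the carbonyl carbon (future C8a) is cut: 8 to acid 6, forward through mixed anhydride 7. The C7=C8 alkene is then cut: 6 to aldehyde 3 and methyl methoxyacetate 4, forward through ester 5.
- The O7 methyl group comes in with 4 and never has to be placed selectively.
- The condensation must give the Z alkene, with the aryl group cis to methoxy.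

**3 to 1.** Three O–C bonds are cut: 3 to 2 to 2,4,6-trihydroxybenzaldehyde 1.
- O4, the future O1'', must differ from O2 and O6, the future O5'' and O7''.
- Its position para to the formyl group makes it the most acidic hydroxyl and the only one not hydrogen-bonded, so it can be addressed first.

## Roads not taken

**Alternative 1:** The cut runs through both O1–C8a bonds. Each pyranone oxygen is replaced by fluorine in the biphenyl bis(1,3-diketone) A2. K2CO3 in hot DMF would let each enolate oxygen displace its ortho fluoride, giving the tetra-O-benzyl 5-O-methyl biflavone A1 in one operation.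
- Merits: the fluorines fix the 8- and 6-linkage beyond doubt. The closure is basic and mild. Intramolecular displacement in 2-fluoroaryl diketones is established. Fluorine also helps to direct metalation for installing the acyl groups.
- Equal point: A1 needs the same chelation-controlled dealkylation at O5 as 21.
- Weak points: the C8–C6'' bond is left for a cross-coupling of two electron-rich halves with four ortho substituents, the least dependable class of biaryl coupling. Each ring that must accept the nucleophile carries two alkoxy donors and only one acyl acceptor. The fluorinated ring A with its differentiated oxygens still has to be built by stepwise substitution.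
- Comparison: this road is more convergent and needs neither light nor diazo compounds, and in that respect it is better. The chosen plan never forms the hindered axis by coupling, and ring A appears with its three oxygens already distinct.

**Alternative 2:** The cut is C4a–C5. Ring A would be closed onto an existing 4-pyranone. Under an equilibrating non-nucleophilic base, the extended enolate of keto ester A4 attacks its terminal ester through the pyranone carbon next to the side chain. After enolisation this gives the 5,7-dihydroxy-8-arylflavone A3.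
- Merits: rings B and C of unit one are in place before ring A. The aryl–C8 bond is again an sp3 bond at the time of closure. The free 5,7-diol can be methylated at O7 selectively because O5–H is chelated. No hazardous reagent is needed.
- Weak points: the most acidic site of A4 is the methylene between ketone and ester, so the productive dienolate is a minor species. C-acylation at a pyranone ring carbon is unusual and competes with O-acylation and with retro-Claisen cleavage. The triply substituted methine of A4 is hard to assemble. Unit two must still be built afterwards in a second, separate campaign.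
- Comparison: the O7 methylation logic is as clean as in the chosen plan. The chosen plan relies on a cascade whose individual events are each well known, and it builds both pyranones by twofold operations.

**Alternative 3:** The cuts are O1–C8a, C4a–C4 and O1–C2. CsF would release the C4a–C8a aryne from silyl triflate A6. The carboxylate of arylpropiolic acid A7 adds to C8a, the aryl anion at C4a takes over the acyl group, and the phenoxide closes 6-endo onto the ynone to give the penta-O-benzyl biflavone A5.
- Merits: ring C arises in a single step. The all-benzyl product needs only hydrogenolysis, which is gentler than the Lewis acid finish of the chosen plan. The C5 alkoxy group polarises the aryne so that the nucleophile prefers C8a.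
- Weak points: C8a is also the carbon beside the bulky C8 aryl group, so steric and electronic control oppose each other. Proton transfer from the acid to the aryl anion gives a plain aryl ester and ends the sequence. A6 is a benzene with five substituents that already contains the hindered biaryl bond, so the hardest problems are only moved into the precursor.
- Comparison: the final deprotection is better on this road. The chosen plan has far simpler precursors and constructs ring A and its substitution pattern at the same time.

Key step: step 5

Assumption: the structure carries no descriptor for the C8–C6'' axis, so 22 is made as the racemate. Compounds 14 and 15 have a symmetric ring A'' and no stereogenic axis, and all compounds from 16 on are racemic with respect to it.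

## Route

Step 1
Reactants: 1 2,4,6-trihydroxybenzaldehyde
Product: 2 2,6-dihydroxy-4-(methoxymethoxy)benzaldehyde
Conditions: MOMCl (1.0 equiv), i-Pr2NEt, THF, 0 °C
Reagents that add atoms: chloromethyl methyl ether (MOMCl), COCCl
Why: Williamson-type O-alkylation under stoichiometric control; the 4-hydroxyl is para to the formyl group, the most acidic and the only one not hydrogen-bonded to the carbonyl, so one equivalent of reagent should react there first. Over-alkylated material is less polar and separable.

Step 2
Reactants: 2 2,6-dihydroxy-4-(methoxymethoxy)benzaldehyde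
Product: 3 2,6-bis(benzyloxy)-4-(methoxymethoxy)benzaldehyde
Conditions: BnBr (2.4 equiv), K2CO3, DMF, 60 °C
Reagents that add atoms: benzyl bromide, BrCc1ccccc1
Why: Williamson ether synthesis; warm K2CO3/DMF overcomes the hydrogen bond of the ortho hydroxyls, and the formyl group lowers the ring nucleophilicity enough to favour O- over C-benzylation. The acetal is stable to base.

Step 3
Reactants: 3 2,6-bis(benzyloxy)-4-(methoxymethoxy)benzaldehyde, 4 methyl methoxyacetate
Product: 6 (Z)-3-[2,6-bis(benzyloxy)-4-(methoxymethoxy)phenyl]-2-methoxyprop-2-enoic acid, via methyl ester 5 (not isolated)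
Conditions: 4 (3 equiv), NaOMe, THF, 0 to 60 °C; then aq NaOH, MeOH, 50 °C; 1 M HCl to pH 3, 0 °C
Reagents that add atoms: sodium hydroxide (oxygen of the acid OH), [Na+].[OH-]
Why: Claisen-type aldol condensation of an ester enolate with a non-enolisable aldehyde and E1cB loss of hydroxide; the water released already starts the saponification, which is therefore completed in the same pot. The alkene forms under product-stability control with the bulky aryl group trans to the carboxyl group and cis to the small methoxy group (Z), and crystallisation of 6 should remove any E isomer.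

Step 4
Reactants: 6 (Z)-3-[2,6-bis(benzyloxy)-4-(methoxymethoxy)phenyl]-2-methoxyprop-2-enoic acid
Product: 8 (Z)-4-[2,6-bis(benzyloxy)-4-(methoxymethoxy)phenyl]-1-diazo-3-methoxybut-3-en-2-one, via mixed anhydride 7 (not isolated)
Conditions: i-BuOCOCl, N-methylmorpholine, THF, −20 °C; then CH2N2, Et2O, 0 °C to rt
Reagents that add atoms: diazomethane, C=[N+]=[N-]; isobutyl chloroformate, CC(C)COC(=O)Cl (atoms only in 7)
Why: Arndt–Eistert-type acylation of diazomethane through a mixed carbonic anhydride, which avoids the HCl that acid chloride formation would release onto the acetal and the enol ether. The alkene is trisubstituted, donor-substituted and shielded by the di-ortho-substituted arene, hence a poor dipolarophile, so acylation should outrun pyrazoline formation.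

Step 5
Reactants: 8 (Z)-4-[2,6-bis(benzyloxy)-4-(methoxymethoxy)phenyl]-1-diazo-3-methoxybut-3-en-2-one, 9 ethoxyacetylene
Product: 14 2',6'-bis(benzyloxy)-4-ethoxy-6-methoxy-4'-(methoxymethoxy)biphenyl-2-ol, via vinylketene 10 (not isolated), via vinylcyclobutenone 11 (not isolated), via dienylketene 12 (not isolated), via cyclohexadienone 13 (not isolated)
Conditions: 9 (4 equiv), hν (300 nm), degassed ClCH2CH2Cl, 25 °C; then 80 °C
Reagents that add atoms: none
Why: The closest known reaction type is the Danheiser benzannulation in its photochemical Wolff form with an alkoxyalkyne. Light expels N2 from 8 and the alkenyl carbon C7 shifts to the diazo carbon C6 with retention of alkene geometry, giving vinylketene 10. The nucleophilic CH terminus of 9 attacks the ketene carbonyl carbon, so the (2+2) cycloaddition gives only 11, with bonds C8a–C4a and C5–C6 and the ethoxy group on C5. On heating, 11 opens reversibly by conrotatory 4π cleavage of C8a–C6; only isomer 12, with the alkenyl arm turned inward, can react on, and it is drained by disrotatory 6π closure (C8–C8a), the event that closes ring A as a six-membered carbocycle. The sp3 centres at C6 of 11 and C8 of 13 are transient and vanish on ring opening and on tautomerisation of 13 to phenol 14, so no stereocentre remains. Two selectivities are needed: the alkyne orientation, secured by the polarity of the ynol ether, and closure at the aryl-bearing terminus, secured by the Z geometry of 8, which places the aryl group outward in 12. The same trans arrangement and the two ortho benzyloxy groups block electrocyclisation of 10 onto its own arene. The excess of 9 keeps 10 from being captured by the phenol 14 as it forms.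

Step 6
Reactants: 14 2',6'-bis(benzyloxy)-4-ethoxy-6-methoxy-4'-(methoxymethoxy)biphenyl-2-ol
Product: 15 2',6'-bis(benzyloxy)-4-ethoxy-6-methoxybiphenyl-2,4'-diol
Conditions: HCl (cat.), MeOH–THF, 45 °C
Reagents that add atoms: none
Why: Acid-catalysed acetal exchange (MOM cleavage); methanol traps the formaldehyde unit as dimethoxymethane and keeps it away from the electron-rich rings. Aryl benzyl, ethyl and methyl ethers are inert to dilute acid at this temperature.

Step 7
Reactants: 15 2',6'-bis(benzyloxy)-4-ethoxy-6-methoxybiphenyl-2,4'-diol
Product: 16 2',6'-bis(benzyloxy)-4-ethoxy-2,4'-dihydroxy-6-methoxybiphenyl-3,3'-dicarbaldehyde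
Conditions: MgCl2, Et3N, (CH2O)n, MeCN, reflux; 1 M HCl work-up
Reagents that add atoms: formaldehyde (as paraformaldehyde), C=O
Why: Twofold Casnati–Skattebøl ortho-formylation; the magnesium phenoxide binds formaldehyde and delivers it through a cyclic transition state to an ortho carbon only, and a second formaldehyde accepts hydride (Oppenauer-type) to give the aldehyde. In ring A the only free ortho carbon is C4a (biphenyl C3) and the para carbon C6 is out of reach; in ring A'' the two ortho carbons are equivalent and the first formyl group, held as a magnesium chelate, deactivates the ring towards a second. The basic medium leaves all ethers untouched.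

Step 8
Reactants: 16 2',6'-bis(benzyloxy)-4-ethoxy-2,4'-dihydroxy-6-methoxybiphenyl-3,3'-dicarbaldehyde, 17 1-(benzyloxy)-4-ethynylbenzene
Product: 18 2',6'-bis(benzyloxy)-3,3'-bis{3-[4-(benzyloxy)phenyl]-1-hydroxyprop-2-yn-1-yl}-4-ethoxy-6-methoxybiphenyl-2,4'-diol (mixture of diastereomers)
Conditions: 17 (5 equiv), n-BuLi, THF, −78 °C; then 16, −78 °C to rt; aq NH4Cl
Reagents that add atoms: none
Why: 1,2-Addition of a lithium acetylide to unprotected salicylaldehyde-type aldehydes; two equivalents serve as base for the phenols and regenerate 17, which is recovered. The two carbinol centres form without control relative to each other and to the axis, which does not matter because step 9 removes them.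

Step 9
Reactants: 18 2',6'-bis(benzyloxy)-3,3'-bis{3-[4-(benzyloxy)phenyl]-1-hydroxyprop-2-yn-1-yl}-4-ethoxy-6-methoxybiphenyl-2,4'-diol
Product: 19 1,1'-[2',6'-bis(benzyloxy)-4-ethoxy-2,4'-dihydroxy-6-methoxybiphenyl-3,3'-diyl]bis{3-[4-(benzyloxy)phenyl]prop-2-yn-1-one}
Conditions: activated MnO2, CH2Cl2, rt
Reagents that add atoms: none
Why: MnO2 oxidation of doubly activated (benzylic and propargylic) alcohols, a neutral heterogeneous method used for ortho-hydroxyaryl propargylic alcohols. The crude carbinol is used at once, and each ynone formed is stabilised by a hydrogen bond from its ortho hydroxyl.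

Step 10
Reactants: 19 1,1'-[2',6'-bis(benzyloxy)-4-ethoxy-2,4'-dihydroxy-6-methoxybiphenyl-3,3'-diyl]bis{3-[4-(benzyloxy)phenyl]prop-2-yn-1-one}
Product: 21 5,7-bis(benzyloxy)-2-[4-(benzyloxy)phenyl]-6-{2-[4-(benzyloxy)phenyl]-5-ethoxy-7-methoxy-4-oxo-4H-chromen-8-yl}-4H-chromen-4-one, via bis-enaminone 20 (not isolated)
Conditions: Et2NH, EtOH–THF, rt to 60 °C
Reagents that add atoms: diethylamine, CCNCC (atoms only in 20)
Why: Amine-mediated cyclisation of ortho-hydroxyaryl ynones; conjugate addition of Et2NH gives the enaminone, and the phenol then replaces the amine at the same carbon by addition–elimination, so only the six-membered pyranone can form and the 5-exo (aurone) path is excluded. Each acyl group has a single free ortho hydroxyl (O on C8a, O on C8a''), so the 8- and 6-linkages are fixed.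

Step 11
Reactants: 21 5,7-bis(benzyloxy)-2-[4-(benzyloxy)phenyl]-6-{2-[4-(benzyloxy)phenyl]-5-ethoxy-7-methoxy-4-oxo-4H-chromen-8-yl}-4H-chromen-4-one
Product: 22 7'-O-methylagathisflavone, 8-[5,7-dihydroxy-2-(4-hydroxyphenyl)-4-oxo-4H-chromen-6-yl]-5-hydroxy-2-(4-hydroxyphenyl)-7-methoxy-4H-chromen-4-one
Conditions: BCl3 (excess), C6HMe5, CH2Cl2, −78 °C to rt; H2O
Reagents that add atoms: none
Why: BCl3 ether cleavage with pentamethylbenzene as a non-basic benzyl cation scavenger removes the four benzyl groups at low temperature. On warming, boron chelated between O4 and O5 activates the peri ethyl ether for attack by chloride, the known selective 5-O-dealkylation of flavones. The unchelated 7-methyl ether is not cleaved by BCl3 under these conditions, and the absence of hot protic acid avoids Wessely–Moser isomerisation.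

## Compound list

1 | 2,4,6-trihydroxybenzaldehyde | O=Cc1c(O)cc(O)cc1O | starting material
2 | 2,6-dihydroxy-4-(methoxymethoxy)benzaldehyde | O=Cc1c(O)cc(OCOC)cc1O | intermediate
3 | 2,6-bis(benzyloxy)-4-(methoxymethoxy)benzaldehyde | O=Cc1c(OCc2ccccc2)cc(OCOC)cc1OCc1ccccc1 | intermediate
4 | methyl methoxyacetate | COCC(=O)OC | starting material
5 | methyl (Z)-3-[2,6-bis(benzyloxy)-4-(methoxymethoxy)phenyl]-2-methoxyprop-2-enoate | CO/C(=C\c1c(OCc2ccccc2)cc(OCOC)cc1OCc1ccccc1)C(=O)OC | intermediate
6 | (Z)-3-[2,6-bis(benzyloxy)-4-(methoxymethoxy)phenyl]-2-methoxyprop-2-enoic acid | CO/C(=C\c1c(OCc2ccccc2)cc(OCOC)cc1OCc1ccccc1)C(=O)O | intermediate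
7 | (Z)-3-[2,6-bis(benzyloxy)-4-(methoxymethoxy)phenyl]-2-methoxyprop-2-enoic isobutyl carbonic anhydride | CO/C(=C\c1c(OCc2ccccc2)cc(OCOC)cc1OCc1ccccc1)C(=O)OC(=O)OCC(C)C | intermediate
8 | (Z)-4-[2,6-bis(benzyloxy)-4-(methoxymethoxy)phenyl]-1-diazo-3-methoxybut-3-en-2-one | CO/C(=C\c1c(OCc2ccccc2)cc(OCOC)cc1OCc1ccccc1)C(=O)C=[N+]=[N-] | intermediate
9 | ethoxyacetylene | C#COCC | starting material
10 | (Z)-4-[2,6-bis(benzyloxy)-4-(methoxymethoxy)phenyl]-3-methoxybuta-1,3-dien-1-one | CO/C(=C\c1c(OCc2ccccc2)cc(OCOC)cc1OCc1ccccc1)C=C=O | intermediate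
11 | 4-{(Z)-2-[2,6-bis(benzyloxy)-4-(methoxymethoxy)phenyl]-1-methoxyethenyl}-3-ethoxycyclobut-2-en-1-one (racemic) | CCOC1=CC(=O)C1/C(OC)=C/c1c(OCc2ccccc2)cc(OCOC)cc1OCc1ccccc1 | intermediate
12 | (3E,5Z)-6-[2,6-bis(benzyloxy)-4-(methoxymethoxy)phenyl]-3-ethoxy-5-methoxyhexa-1,3,5-trien-1-one | O=C=C/C(OCC)=C\C(OC)=C\c1c(OCc2ccccc2)cc(OCOC)cc1OCc1ccccc1 | intermediate
13 | 6-[2,6-bis(benzyloxy)-4-(methoxymethoxy)phenyl]-3-ethoxy-5-methoxycyclohexa-2,4-dien-1-one (racemic) | O=C1C=C(OCC)C=C(OC)C1c1c(OCc2ccccc2)cc(OCOC)cc1OCc1ccccc1 | intermediate
14 | 2',6'-bis(benzyloxy)-4-ethoxy-6-methoxy-4'-(methoxymethoxy)biphenyl-2-ol | COc1cc(OCC)cc(O)c1-c1c(OCc2ccccc2)cc(OCOC)cc1OCc1ccccc1 | intermediate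
15 | 2',6'-bis(benzyloxy)-4-ethoxy-6-methoxybiphenyl-2,4'-diol | COc1cc(OCC)cc(O)c1-c1c(OCc2ccccc2)cc(O)cc1OCc1ccccc1 | intermediate
16 | 2',6'-bis(benzyloxy)-4-ethoxy-2,4'-dihydroxy-6-methoxybiphenyl-3,3'-dicarbaldehyde (racemic axis) | COc1cc(OCC)c(C=O)c(O)c1-c1c(OCc2ccccc2)cc(O)c(C=O)c1OCc1ccccc1 | intermediate
17 | 1-(benzyloxy)-4-ethynylbenzene | C#Cc1ccc(OCc2ccccc2)cc1 | starting material
18 | 2',6'-bis(benzyloxy)-3,3'-bis{3-[4-(benzyloxy)phenyl]-1-hydroxyprop-2-yn-1-yl}-4-ethoxy-6-methoxybiphenyl-2,4'-diol (mixture of diastereomers) | COc1cc(OCC)c(C(O)C#Cc2ccc(OCc3ccccc3)cc2)c(O)c1-c1c(OCc2ccccc2)cc(O)c(C(O)C#Cc2ccc(OCc3ccccc3)cc2)c1OCc1ccccc1 | intermediate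
19 | 1,1'-[2',6'-bis(benzyloxy)-4-ethoxy-2,4'-dihydroxy-6-methoxybiphenyl-3,3'-diyl]bis{3-[4-(benzyloxy)phenyl]prop-2-yn-1-one} | COc1cc(OCC)c(C(=O)C#Cc2ccc(OCc3ccccc3)cc2)c(O)c1-c1c(OCc2ccccc2)cc(O)c(C(=O)C#Cc2ccc(OCc3ccccc3)cc2)c1OCc1ccccc1 | intermediate
20 | 1,1'-[2',6'-bis(benzyloxy)-4-ethoxy-2,4'-dihydroxy-6-methoxybiphenyl-3,3'-diyl]bis{3-[4-(benzyloxy)phenyl]-3-(diethylamino)prop-2-en-1-one} (alkene geometry not defined) | COc1cc(OCC)c(C(=O)C=C(N(CC)CC)c2ccc(OCc3ccccc3)cc2)c(O)c1-c1c(OCc2ccccc2)cc(O)c(C(=O)C=C(N(CC)CC)c2ccc(OCc3ccccc3)cc2)c1OCc1ccccc1 | intermediate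
21 | 5,7-bis(benzyloxy)-2-[4-(benzyloxy)phenyl]-6-{2-[4-(benzyloxy)phenyl]-5-ethoxy-7-methoxy-4-oxo-4H-chromen-8-yl}-4H-chromen-4-one | COc1cc(OCC)c2c(=O)cc(-c3ccc(OCc4ccccc4)cc3)oc2c1-c1c(OCc4ccccc4)cc2oc(-c3ccc(OCc4ccccc4)cc3)cc(=O)c2c1OCc1ccccc1 | intermediate
22 | 7'-O-methylagathisflavone | COc1cc(O)c2c(=O)cc(-c3ccc(O)cc3)oc2c1-c1c(O)cc2oc(-c3ccc(O)cc3)cc(=O)c2c1O | target

## Step count and risks

Total step count: 11. Longest linear sequence: 11 steps (1 to 22). Compounds 4, 9 and 17 are bought.

**Risk at step 5 (key step).**
- What may go wrong: the styryl enol ether chromophore of 8, 10 and 11 absorbs in the same region as the diazoketone. Photoisomerisation of the C7=C8 alkene can then turn the bulky aryl group inward. That would slow the 6π closure and leave the ketenes time to dimerise or to acylate the phenol already formed.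
- Fallback, separating ketene formation from light: from 8, a Wolff rearrangement catalysed by PhCO2Ag in aqueous THF with Et3N in the dark (Arndt–Eistert homologation) would give (Z)-4-[2,6-bis(benzyloxy)-4-(methoxymethoxy)phenyl]-3-methoxybut-3-enoic acid F1.
- 1-Chloro-N,N,2-trimethylprop-1-en-1-amine would convert F1 under neutral conditions into (Z)-4-[2,6-bis(benzyloxy)-4-(methoxymethoxy)phenyl]-3-methoxybut-3-enoyl chloride F2.
- Slow addition of Et3N to F2 and excess 9 in toluene generates 10 by dehydrochlorination. Cyclobutenone 11 can then be isolated, purified and heated on its own. The sequence returns to the route at 14.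

**Risk at step 4.**
- What may go wrong: dipolar cycloaddition of diazomethane to the conjugated alkene, and attack at the carbonate carbonyl of 7, which returns the acid as its ester.
- Fallback without diazomethane: from 6, MeLi (2 equiv, THF, −78 to 0 °C) would give (Z)-4-[2,6-bis(benzyloxy)-4-(methoxymethoxy)phenyl]-3-methoxybut-3-en-2-one F3.
- LiN(SiMe3)2 and then CF3CO2CH2CF3 would give (Z)-6-[2,6-bis(benzyloxy)-4-(methoxymethoxy)phenyl]-1,1,1-trifluoro-5-methoxyhex-5-ene-2,4-dione F4.
- Detrifluoroacetylative diazo transfer with MsN3, Et3N and water in MeCN returns to the route at 8.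

**Risk at step 3.**
- What may go wrong: the aldol addition to an electron-rich, di-ortho-substituted aldehyde is reversible and may lie on the side of the reactants. Self-condensation of 4 then consumes the ester. Geometric control may also be incomplete.
- Fallback: an irreversible Horner–Wadsworth–Emmons olefination from 3 with methyl 2-(dimethoxyphosphoryl)-2-methoxyacetate and LiN(SiMe3)2 in THF. The Z ester 5 is separated by chromatography and saponified with LiOH, returning to the route at 6. This makes no compound outside the list (F0).

**Risk at step 8 (and with it steps 7 and 9).**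
- What may go wrong: addition to phenoxide-deactivated aldehydes may be sluggish. The very electron-rich ortho-hydroxybenzylic propargylic alcohols may lose water by ionisation and oligomerise. The free phenols may be attacked in the following oxidation.
- Fallback, replacing acetylide addition by enolate acylation and bypassing steps 7 to 10: from 15, C-acetylation ortho to each hydroxyl with Ac2O/BF3·OEt2 at rt (Friedel–Crafts/Fries manifold under chelate control) would give 1,1'-[2',6'-bis(benzyloxy)-4-ethoxy-2,4'-dihydroxy-6-methoxybiphenyl-3,3'-diyl]diethanone F5.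
- Twofold crossed Claisen condensation with methyl 4-(benzyloxy)benzoate and LiN(SiMe3)2, the direct variant of the Baker–Venkataraman route, would give 1,1'-[2',6'-bis(benzyloxy)-4-ethoxy-2,4'-dihydroxy-6-methoxybiphenyl-3,3'-diyl]bis{3-[4-(benzyloxy)phenyl]propane-1,3-dione} F6.
- Cyclodehydration with catalytic TsOH in warm toluene returns to the route at 21.
- This fallback has its own weak point, exposure of the O5'' benzyl ether to a Lewis acid, which is why it ranks second.

**Risk at step 11.**
- What may go wrong: the 7-methyl group may be lost by delivery of boron from the neighbouring O5'' or O7'' borate. De-ethylation may be incomplete at the temperature that spares the methyl ether. The freed phloroglucinol rings may be C-benzylated.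
- Fallback, an orthogonal two-stage release: from 21, hydrogenolysis (H2, Pd/C, THF–MeOH) removes all benzyl groups without cations and would give 8-[5,7-dihydroxy-2-(4-hydroxyphenyl)-4-oxo-4H-chromen-6-yl]-5-ethoxy-2-(4-hydroxyphenyl)-7-methoxy-4H-chromen-4-one F7.
- The single chelated ether of F7 is then cleaved with AlCl3 in MeCN, arriving at 22.

## Further compounds

F1 | step 5 | (Z)-4-[2,6-bis(benzyloxy)-4-(methoxymethoxy)phenyl]-3-methoxybut-3-enoic acid | CO/C(=C\c1c(OCc2ccccc2)cc(OCOC)cc1OCc1ccccc1)CC(=O)O
F2 | step 5 | (Z)-4-[2,6-bis(benzyloxy)-4-(methoxymethoxy)phenyl]-3-methoxybut-3-enoyl chloride | CO/C(=C\c1c(OCc2ccccc2)cc(OCOC)cc1OCc1ccccc1)CC(=O)Cl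
F3 | step 4 | (Z)-4-[2,6-bis(benzyloxy)-4-(methoxymethoxy)phenyl]-3-methoxybut-3-en-2-one | CO/C(=C\c1c(OCc2ccccc2)cc(OCOC)cc1OCc1ccccc1)C(C)=O
F4 | step 4 | (Z)-6-[2,6-bis(benzyloxy)-4-(methoxymethoxy)phenyl]-1,1,1-trifluoro-5-methoxyhex-5-ene-2,4-dione | CO/C(=C\c1c(OCc2ccccc2)cc(OCOC)cc1OCc1ccccc1)C(=O)CC(=O)C(F)(F)F
F0 | step 3 | none | none
F5 | step 8 | 1,1'-[2',6'-bis(benzyloxy)-4-ethoxy-2,4'-dihydroxy-6-methoxybiphenyl-3,3'-diyl]diethanone | COc1cc(OCC)c(C(C)=O)c(O)c1-c1c(OCc2ccccc2)cc(O)c(C(C)=O)c1OCc1ccccc1
F6 | step 8 | 1,1'-[2',6'-bis(benzyloxy)-4-ethoxy-2,4'-dihydroxy-6-methoxybiphenyl-3,3'-diyl]bis{3-[4-(benzyloxy)phenyl]propane-1,3-dione} | COc1cc(OCC)c(C(=O)CC(=O)c2ccc(OCc3ccccc3)cc2)c(O)c1-c1c(OCc2ccccc2)cc(O)c(C(=O)CC(=O)c2ccc(OCc3ccccc3)cc2)c1OCc1ccccc1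
F7 | step 11 | 8-[5,7-dihydroxy-2-(4-hydroxyphenyl)-4-oxo-4H-chromen-6-yl]-5-ethoxy-2-(4-hydroxyphenyl)-7-methoxy-4H-chromen-4-one | COc1cc(OCC)c2c(=O)cc(-c3ccc(O)cc3)oc2c1-c1c(O)cc2oc(-c3ccc(O)cc3)cc(=O)c2c1O
A1 | alternative 1 | 5,7-bis(benzyloxy)-2-[4-(benzyloxy)phenyl]-6-{2-[4-(benzyloxy)phenyl]-5,7-dimethoxy-4-oxo-4H-chromen-8-yl}-4H-chromen-4-one | COc1cc(OC)c2c(=O)cc(-c3ccc(OCc4ccccc4)cc3)oc2c1-c1c(OCc4ccccc4)cc2oc(-c3ccc(OCc4ccccc4)cc3)cc(=O)c2c1OCc1ccccc1
A2 | alternative 1 | 1,1'-[2',6'-bis(benzyloxy)-2,4'-difluoro-4,6-dimethoxybiphenyl-3,3'-diyl]bis{3-[4-(benzyloxy)phenyl]propane-1,3-dione} | COc1cc(OC)c(C(=O)CC(=O)c2ccc(OCc3ccccc3)cc2)c(F)c1-c1c(OCc2ccccc2)cc(F)c(C(=O)CC(=O)c2ccc(OCc3ccccc3)cc2)c1OCc1ccccc1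
A3 | alternative 2 | 8-[4-(allyloxy)-2,6-bis(benzyloxy)phenyl]-2-[4-(benzyloxy)phenyl]-5,7-dihydroxy-4H-chromen-4-one | Oc1cc(O)c2c(=O)cc(-c3ccc(OCc4ccccc4)cc3)oc2c1-c1c(OCc2ccccc2)cc(OCC=C)cc1OCc1ccccc1
A4 | alternative 2 | methyl 4-[4-(allyloxy)-2,6-bis(benzyloxy)phenyl]-4-{6-[4-(benzyloxy)phenyl]-4-oxo-4H-pyran-2-yl}-3-oxobutanoate (racemic) | COC(=O)CC(=O)C(c1c(OCc2ccccc2)cc(OCC=C)cc1OCc1ccccc1)c1cc(=O)cc(-c2ccc(OCc3ccccc3)cc2)o1
A5 | alternative 3 | 5,7-bis(benzyloxy)-6-{5-(benzyloxy)-2-[4-(benzyloxy)phenyl]-7-methoxy-4-oxo-4H-chromen-8-yl}-2-[4-(benzyloxy)phenyl]-4H-chromen-4-one | COc1cc(OCc4ccccc4)c2c(=O)cc(-c3ccc(OCc4ccccc4)cc3)oc2c1-c1c(OCc4ccccc4)cc2oc(-c3ccc(OCc4ccccc4)cc3)cc(=O)c2c1OCc1ccccc1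
A6 | alternative 3 | 3-(benzyloxy)-6-{5,7-bis(benzyloxy)-2-[4-(benzyloxy)phenyl]-4-oxo-4H-chromen-6-yl}-5-methoxy-2-(trimethylsilyl)phenyl trifluoromethanesulfonate | COc1cc(OCc2ccccc2)c([Si](C)(C)C)c(OS(=O)(=O)C(F)(F)F)c1-c1c(OCc2ccccc2)cc2oc(-c3ccc(OCc4ccccc4)cc3)cc(=O)c2c1OCc1ccccc1
A7 | alternative 3 | 3-[4-(benzyloxy)phenyl]prop-2-ynoic acid | OC(=O)C#Cc1ccc(OCc2ccccc2)cc1
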